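**Retrosynthetic overview**
1. Target: (2S)-6-geranyl-5,7-dihydroxy-3',4'-dimethoxyflavanone; the last disconnection removes two MOM ethers (O5, O7).
2. Key disconnection: O1–C2 of the pyranone ring (retro-oxa-Michael) after adding an allyl ester back at C3, giving an acyclic alkylidene β-keto ester (E/Z mixture) that comes from an A-ring β-keto ester and veratraldehyde (Knoevenagel at C2=C3).
3. Enabling feature: C3 of the pyranone ring is a bare CH2 between the C4 ketone and C2, so it can carry a removable ester that makes C2=C3 a doubly activated acceptor with a 1,3-dicarbonyl handle for a chiral catalyst; O1 is a phenol oxygen β to C4=O; C2 is the only stereocentre, so alkene isomers and C3 epimers can all funnel into it.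
4. A-ring piece: β-keto ester from an aldehyde (C4) and allyl acetate (C3); the aldehyde from ortho-formylation of the C2-symmetric 4-geranyl-3,5-bis(MOM-oxy)phenol, made by directed metalation/geranylation of resorcinol bis-MOM ether and C–H borylation/oxidation (O1). The symmetry fixes the 6-geranyl pattern.
5. Ring order: rings A (resorcinol) and B (veratraldehyde) are bought; the pyranone ring C is the only ring built and is closed last.

Key step: step 8

Assumption: the quinidine-derived member of the pseudoenantiomeric cinchona thiourea pair is taken as the one that gives the (2S) series; if the sense of induction is the opposite, the quinine-derived member replaces it with no other change. "Geranyl" means (2E)-3,7-dimethylocta-2,6-dien-1-yl throughout.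

**Route**

Step 1
Reactants: 1 resorcinol
Product: 2 1,3-bis(methoxymethoxy)benzene
Conditions: NaH (2.4 equiv), MOMCl (2.4 equiv), DMF, 0 → 23 °C
Reagents that add atoms: chloromethyl methyl ether, COCCl
Why: Double Williamson-type O-alkylation of the bis-phenoxide gives the bis-MOM acetal, which later protects O5 and O7 and serves as the cooperative directing pair for ortho-lithiation.

Step 2
Reactants: 2 1,3-bis(methoxymethoxy)benzene; 3 geranyl bromide
Product: 5 2-geranyl-1,3-bis(methoxymethoxy)benzene, via aryllithium 4 (not isolated)
Conditions: n-BuLi (1.1 equiv), THF, 0 °C; CuI (10 mol %), then 3, −78 → 0 °C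
Reagents that add atoms: none
Why: Directed ortho-metalation takes place at C2 between the two chelating MOM groups, and copper-catalysed SN2 allylation of the aryllithium at the α-carbon of geranyl bromide should keep the (E)-alkene.

Step 3
Reactants: 5 2-geranyl-1,3-bis(methoxymethoxy)benzene
Product: 7 4-geranyl-3,5-bis(methoxymethoxy)phenol, via arylboronate 6 (not isolated)
Conditions: [Ir(OMe)(cod)]2 (1.5 mol %), dtbpy (3 mol %), B2pin2 (0.6 equiv), THF, 60 °C; then 30% H2O2, aq NaOH, 0 °C
Reagents that add atoms: hydrogen peroxide, OO (the phenol oxygen of 7); bis(pinacolato)diboron, CC1(C)OB(OC1(C)C)B1OC(C)(C)C(C)(C)O1 (the boryl group of 6 only)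
Why: Sterically controlled iridium-catalysed C–H borylation should occur at the only arene C–H without an ortho substituent (para to the geranyl group) while the hindered trisubstituted alkenes stay intact, and basic peroxide oxidation of the C–B bond, which does not epoxidise unactivated alkenes, gives the symmetric phenol.

Step 4
Reactants: 7 4-geranyl-3,5-bis(methoxymethoxy)phenol
Product: 8 3-geranyl-6-hydroxy-2,4-bis(methoxymethoxy)benzaldehyde
Conditions: MgCl2 (2 equiv), Et3N (4 equiv), (CH2O)n (6 equiv), MeCN, 80 °C
Reagents that add atoms: paraformaldehyde (as formaldehyde), C=O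
Why: Magnesium-mediated ortho-formylation (Casnati–Skattebøl type) delivers the formyl group only ortho to the free hydroxyl, and because the two ortho positions are equivalent by symmetry a single aldehyde results in which the only free phenol (future O1) is para to the geranyl group.

Step 5
Reactants: 8 3-geranyl-6-hydroxy-2,4-bis(methoxymethoxy)benzaldehyde; 9 allyl acetate
Product: 11 allyl 3-[3-geranyl-6-hydroxy-2,4-bis(methoxymethoxy)phenyl]-3-hydroxypropanoate (racemic), via lithium enolate of allyl acetate 10 (not isolated)
Conditions: LDA (3.3 equiv), 9 (3.1 equiv), THF, −78 °C; then 8, −78 °C; aq NH4Cl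
Reagents that add atoms: none
Why: Aldol addition of the ester enolate (one equivalent is consumed by the phenol) forms the future C3–C4 bond, and the racemic carbinol centre is of no consequence because step 6 removes it.

Step 6
Reactants: 11 allyl 3-[3-geranyl-6-hydroxy-2,4-bis(methoxymethoxy)phenyl]-3-hydroxypropanoate
Product: 12 allyl 3-[3-geranyl-6-hydroxy-2,4-bis(methoxymethoxy)phenyl]-3-oxopropanoate
Conditions: activated MnO2 (20 equiv), CH2Cl2, 23 °C
Reagents that add atoms: none
Why: Benzylic oxidation of the ortho-hydroxybenzylic alcohol with MnO2 gives the hydrogen-bonded β-keto ester under neutral conditions that should spare the MOM acetals, the geranyl alkenes and the allyl ester.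

Step 7
Reactants: 12 allyl 3-[3-geranyl-6-hydroxy-2,4-bis(methoxymethoxy)phenyl]-3-oxopropanoate; 13 3,4-dimethoxybenzaldehyde
Product: 14 allyl 3-(3,4-dimethoxyphenyl)-2-[3-geranyl-6-hydroxy-2,4-bis(methoxymethoxy)benzoyl]prop-2-enoate (E/Z mixture)
Conditions: piperidine (0.2 equiv), AcOH (0.2 equiv), 4 Å MS, toluene, 23 °C
Reagents that add atoms: none
Why: Knoevenagel condensation of the active methylene with the aldehyde forms the C2=C3 bond, and the expected E/Z mixture is used as such because step 8 is stereoconvergent.

Step 8
Reactants: 14 allyl 3-(3,4-dimethoxyphenyl)-2-[3-geranyl-6-hydroxy-2,4-bis(methoxymethoxy)benzoyl]prop-2-enoate (E/Z mixture)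
Product: 16 (2S)-2-(3,4-dimethoxyphenyl)-6-geranyl-5,7-bis(methoxymethoxy)chroman-4-one, via flavanone allyl ester 15 (not isolated)
Conditions: quinidine-derived bifunctional thiourea [3,5-(CF3)2C6H3NHC(S)NH-(9-deoxy-epi-quinidin-9-yl)] (10 mol %), toluene, −25 °C; then HCO2H (4 equiv), Et3N (3 equiv), Pd(OAc)2 (5 mol %), PPh3 (20 mol %), THF, −25 → 30 °C
Reagents that add atoms: none
Why: The thiourea of the bifunctional catalyst binds the 1,3-dicarbonyl unit of 14 by double hydrogen bonding while its quinuclidine nitrogen deprotonates and positions the single free phenol, which adds to the benzylidene carbon (oxa-Michael addition), and the resulting 3-allyloxycarbonyl flavanone 15 is then deallylated in the same flask by Pd(0)/formate and loses CO2 as the β-keto acid to leave the C3 methylene. The closest known reaction type is the cinchona-thiourea-catalysed intramolecular oxa-Michael addition of 2-hydroxyaryl alkylidene β-keto esters with subsequent decarboxylation to 2-aryl-chroman-4-ones, joined here to the known Pd-catalysed formate-mediated decarboxylation of allyl β-keto esters, which replaces hot acid that the geranyl chain and the MOM acetals would not tolerate. The pyranone ring is closed by a 6-endo-trig oxa-Michael addition that forms the O1–C2 bond. C2 is the only stereocentre and is set by the catalyst, which shields one face of the benzylidene carbon inside the hydrogen-bonded ion pair; the E and Z isomers of 14 equilibrate through reversible conjugate addition and are expected to funnel into the same (2S) adduct, and the C3 epimers of 15 converge when C3 becomes CH2. The step needs regioselectivity between the two oxygens ortho to the acyl group, secured because the oxygen flanked by the geranyl group carries a MOM group so that only the phenol para to the geranyl chain can close the ring (6- and not 8-geranyl), and chemoselectivity of Pd(0) for the allyl ester over the trisubstituted geranyl alkenes. Excess formic acid protonates the basic catalyst before warming, which is expected to suppress retro-oxa-Michael opening and so protect the C2 configuration.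

Step 9
Reactants: 16 (2S)-2-(3,4-dimethoxyphenyl)-6-geranyl-5,7-bis(methoxymethoxy)chroman-4-one
Product: 17 (2S)-2-(3,4-dimethoxyphenyl)-6-geranyl-5,7-dihydroxychroman-4-one (CNP0268555.1)
Conditions: 3 M aq HCl, MeOH, 35 °C, short contact time
Reagents that add atoms: none
Why: Acid-catalysed transacetalisation of both aryl MOM ethers in methanol frees the 5- and 7-hydroxyls, and the mild temperature is chosen so that neither the geranyl chain between the two phenols cyclises nor the C2 benzylic ether ionises.

**Compound list**
1 | resorcinol (benzene-1,3-diol) | Oc1cccc(O)c1 | starting material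
2 | 1,3-bis(methoxymethoxy)benzene | COCOc1cccc(OCOC)c1 | intermediate
3 | geranyl bromide, (2E)-1-bromo-3,7-dimethylocta-2,6-diene | BrC/C=C(\C)CCC=C(C)C | starting material
4 | 2-lithio-1,3-bis(methoxymethoxy)benzene (not isolated) | [Li]c1c(OCOC)cccc1OCOC | intermediate
5 | 2-[(2E)-3,7-dimethylocta-2,6-dien-1-yl]-1,3-bis(methoxymethoxy)benzene | COCOc1cccc(OCOC)c1C/C=C(\C)CCC=C(C)C | intermediate
6 | 2-[4-geranyl-3,5-bis(methoxymethoxy)phenyl]-4,4,5,5-tetramethyl-1,3,2-dioxaborolane (not isolated) | COCOc1cc(B2OC(C)(C)C(C)(C)O2)cc(OCOC)c1C/C=C(\C)CCC=C(C)C | intermediate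
7 | 4-[(2E)-3,7-dimethylocta-2,6-dien-1-yl]-3,5-bis(methoxymethoxy)phenol | COCOc1cc(O)cc(OCOC)c1C/C=C(\C)CCC=C(C)C | intermediate
8 | 3-[(2E)-3,7-dimethylocta-2,6-dien-1-yl]-6-hydroxy-2,4-bis(methoxymethoxy)benzaldehyde | O=Cc1c(O)cc(OCOC)c(C/C=C(\C)CCC=C(C)C)c1OCOC | intermediate
9 | allyl acetate (prop-2-en-1-yl acetate) | CC(=O)OCC=C | starting material
10 | lithium enolate of allyl acetate (not isolated) | C=C(O[Li])OCC=C | intermediate
11 | allyl 3-[3-geranyl-6-hydroxy-2,4-bis(methoxymethoxy)phenyl]-3-hydroxypropanoate (racemic) | C=CCOC(=O)CC(O)c1c(O)cc(OCOC)c(C/C=C(\C)CCC=C(C)C)c1OCOC | intermediate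
12 | allyl 3-[3-geranyl-6-hydroxy-2,4-bis(methoxymethoxy)phenyl]-3-oxopropanoate | C=CCOC(=O)CC(=O)c1c(O)cc(OCOC)c(C/C=C(\C)CCC=C(C)C)c1OCOC | intermediate
13 | 3,4-dimethoxybenzaldehyde (veratraldehyde) | COc1ccc(C=O)cc1OC | starting material
14 | allyl 3-(3,4-dimethoxyphenyl)-2-[3-geranyl-6-hydroxy-2,4-bis(methoxymethoxy)benzoyl]prop-2-enoate (E/Z mixture at the new alkene) | C=CCOC(=O)C(=Cc1ccc(OC)c(OC)c1)C(=O)c1c(O)cc(OCOC)c(C/C=C(\C)CCC=C(C)C)c1OCOC | intermediate
15 | allyl (2S)-2-(3,4-dimethoxyphenyl)-6-geranyl-5,7-bis(methoxymethoxy)-4-oxochromane-3-carboxylate (C3 epimers, not isolated) | COc1ccc([C@@H]2C(C(=O)OCC=C)C(=O)c3c(cc(OCOC)c(C/C=C(\C)CCC=C(C)C)c3OCOC)O2)cc1OC | intermediate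
16 | (2S)-2-(3,4-dimethoxyphenyl)-6-[(2E)-3,7-dimethylocta-2,6-dien-1-yl]-5,7-bis(methoxymethoxy)chroman-4-one | COc1ccc([C@@H]2CC(=O)c3c(cc(OCOC)c(C/C=C(\C)CCC=C(C)C)c3OCOC)O2)cc1OC | intermediate
17 | (2S)-2-(3,4-dimethoxyphenyl)-6-[(2E)-3,7-dimethylocta-2,6-dien-1-yl]-5,7-dihydroxychroman-4-one | COc1ccc([C@@H]2CC(=O)c3c(cc(O)c(C/C=C(\C)CCC=C(C)C)c3O)O2)cc1OC | target

**Step count**
Total: 9 steps. Longest linear sequence: 9 steps (resorcinol to 17); geranyl bromide, allyl acetate and veratraldehyde enter as bought materials.

**Steps most likely to fail**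

Step 8. The catalyst may discriminate the faces of the benzylidene carbon poorly with the small allyl ester and the MOM-twisted aroyl group. The two alkene isomers may also converge incompletely, or the C2 configuration may erode by retro-oxa-Michael opening during decarboxylation. Fallback (resolution in place of asymmetric catalysis): setting out from 14, ring closure without chiral control (DBU 5 mol %, toluene, 0 °C) should give the racemic flavanone allyl ester F1. This is deallylated and decarboxylated in the same flask (HCO2H/Et3N, cat. Pd(OAc)2/PPh3, THF) to the racemic bis-MOM flavanone F2. Preparative HPLC on an amylose carbamate chiral stationary phase then separates the (2S)-enantiomer from the (2R)-enantiomer F3. F3 is returned to F2 by base-mediated ring opening and re-closure (cat. DBU) and resolved again. The route is rejoined at 16.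

Step 3. The geranyl alkenes may be borylated or hydroborated in competition, or the diene may inhibit the iridium catalyst, so that the meta C–H functionalisation stalls. Fallback (oxygenate before the alkenes are present, with a silyl relay): setting out from 2, the same borylation gives the arylboronate F4, and H2O2/NaOH oxidation gives 3,5-bis(methoxymethoxy)phenol F5. Silylation (TIPSCl, imidazole, DMF) gives the triisopropylsilyl ether F6. n-BuLi in THF at 0 °C lithiates between the two MOM groups, the bulky silyl ether being a poor director, to give the aryllithium F7. CuI (10 mol %) and geranyl bromide give the geranylated silyl ether F8, and TBAF in THF at 0 °C rejoins the route at 7.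

Step 7. The hindered, hydrogen-bonded aroylacetate may condense slowly with the electron-rich aldehyde. Meanwhile the free phenol may lactonise onto the allyl ester or close the ring prematurely and unselectively under amine catalysis. Fallback (mask the nucleophilic oxygen during the condensation): setting out from 12, silylation (TBSCl, imidazole, DMF) gives the silyl-protected β-keto ester F9. The same Knoevenagel condensation with 13 gives the silyl-protected alkylidene F10. Non-basic desilylation (HF·pyridine, THF, 0 °C) releases the phenol in protonated form and rejoins the route at 14.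

**Further compounds**
F1 | step 8 | allyl 2-(3,4-dimethoxyphenyl)-6-geranyl-5,7-bis(methoxymethoxy)-4-oxochromane-3-carboxylate (racemic, not isolated) | COc1ccc(C2C(C(=O)OCC=C)C(=O)c3c(cc(OCOC)c(C/C=C(\C)CCC=C(C)C)c3OCOC)O2)cc1OC
F2 | step 8 | racemic 2-(3,4-dimethoxyphenyl)-6-geranyl-5,7-bis(methoxymethoxy)chroman-4-one | COc1ccc(C2CC(=O)c3c(cc(OCOC)c(C/C=C(\C)CCC=C(C)C)c3OCOC)O2)cc1OC
F3 | step 8 | (2R)-2-(3,4-dimethoxyphenyl)-6-geranyl-5,7-bis(methoxymethoxy)chroman-4-one | COc1ccc([C@H]2CC(=O)c3c(cc(OCOC)c(C/C=C(\C)CCC=C(C)C)c3OCOC)O2)cc1OC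
F4 | step 3 | 2-[3,5-bis(methoxymethoxy)phenyl]-4,4,5,5-tetramethyl-1,3,2-dioxaborolane | COCOc1cc(OCOC)cc(B2OC(C)(C)C(C)(C)O2)c1
F5 | step 3 | 3,5-bis(methoxymethoxy)phenol | COCOc1cc(O)cc(OCOC)c1
F6 | step 3 | [3,5-bis(methoxymethoxy)phenoxy]triisopropylsilane | COCOc1cc(O[Si](C(C)C)(C(C)C)C(C)C)cc(OCOC)c1
F7 | step 3 | [4-lithio-3,5-bis(methoxymethoxy)phenoxy]triisopropylsilane (not isolated) | [Li]c1c(OCOC)cc(O[Si](C(C)C)(C(C)C)C(C)C)cc1OCOC
F8 | step 3 | [4-geranyl-3,5-bis(methoxymethoxy)phenoxy]triisopropylsilane | COCOc1cc(O[Si](C(C)C)(C(C)C)C(C)C)cc(OCOC)c1C/C=C(\C)CCC=C(C)C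
F9 | step 7 | allyl 3-[6-(tert-butyldimethylsilyloxy)-3-geranyl-2,4-bis(methoxymethoxy)phenyl]-3-oxopropanoate | C=CCOC(=O)CC(=O)c1c(O[Si](C)(C)C(C)(C)C)cc(OCOC)c(C/C=C(\C)CCC=C(C)C)c1OCOC
F10 | step 7 | allyl 2-[6-(tert-butyldimethylsilyloxy)-3-geranyl-2,4-bis(methoxymethoxy)benzoyl]-3-(3,4-dimethoxyphenyl)prop-2-enoate (E/Z mixture) | C=CCOC(=O)C(=Cc1ccc(OC)c(OC)c1)C(=O)c1c(O[Si](C)(C)C(C)(C)C)cc(OCOC)c(C/C=C(\C)CCC=C(C)C)c1OCOC
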